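**Retrosynthetic overview**
1. Last operation: base-catalysed removal of two N-Boc groups. Acid is avoided because it would protodeiodinate the 4-iodooxazole.
2. Oxazole C2–pyrrole C2 bond: site-selective Suzuki–Miyaura coupling of a 2,4-diiodooxazole with N-Boc-pyrrol-2-ylboronic acid.
3. Both C–I bonds: one-pot double deprotonation/iodination (C4 first, then C2) of an N-Boc 5-(indol-3-yl)oxazole.
4. Oxazole ring: van Leusen reaction of TosMIC with the indole-3-carbaldehyde, which comes from Vilsmeier–Haack formylation of 6-bromo-4-methoxyindole.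
5. Ring order: the indole is bought, the oxazole is the only ring built (second step), and the pyrrole is bought and attached (fifth step).

Assumption: the target SMILES holds no stereocentre and no hindered axis, so the compound is achiral and needs no enantiocontrol; 1, 4 and 13 are taken as catalogue chemicals.

**Route**

Step 1
Reactants: 1 6-bromo-4-methoxy-1H-indole
Product: 3 6-bromo-4-methoxy-1H-indole-3-carbaldehyde, via iminium salt 2 (not isolated)
Conditions: POCl3 (1.2 equiv), DMF, 0 → 40 °C; then 2 M aq. NaOH, 0 °C → rt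
Reagents that add atoms: DMF, CN(C)C=O (formyl carbon); water, O (formyl oxygen, on hydrolysis)
Why: In this Vilsmeier–Haack formylation the chloroiminium ion made from POCl3 and DMF attacks the enamine-like C3 of the indole and base hydrolyses iminium salt 2 to the aldehyde, while Br and OMe are inert and no stereocentre is formed.

Step 2
Reactants: 3 6-bromo-4-methoxy-1H-indole-3-carbaldehyde; 4 p-toluenesulfonylmethyl isocyanide (TosMIC)
Product: 6 5-(6-bromo-4-methoxy-1H-indol-3-yl)oxazole, via 4-tosyloxazoline 5 (not isolated)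
Conditions: TosMIC (1.2 equiv), K2CO3 (2.5 equiv), MeOH, reflux
Reagents that add atoms: TosMIC (4), Cc1ccc(cc1)S(=O)(=O)C[N+]#[C-] (oxazole C4, N3 and C2)
Why: In this van Leusen oxazole synthesis deprotonated TosMIC adds to the aldehyde, the alkoxide closes onto the isocyanide carbon to give oxazoline 5, and base-induced loss of p-toluenesulfinate aromatises the ring and erases the two transient (racemic, trans) stereocentres.

Step 3
Reactants: 6 5-(6-bromo-4-methoxy-1H-indol-3-yl)oxazole
Product: 7 tert-butyl 6-bromo-4-methoxy-3-(oxazol-5-yl)indole-1-carboxylate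
Conditions: Boc2O (1.2 equiv), DMAP (10 mol %), MeCN, rt
Reagents that add atoms: di-tert-butyl dicarbonate (Boc2O), CC(C)(C)OC(=O)OC(=O)OC(C)(C)C
Why: This DMAP-catalysed N-acylation (carbamate protection) removes the acidic indole N–H before the lithiation and damps the indole ring towards iodine, and no stereocentre is formed.

Step 4
Reactants: 7 tert-butyl 6-bromo-4-methoxy-3-(oxazol-5-yl)indole-1-carboxylate
Product: 12 tert-butyl 6-bromo-3-(2,4-diiodooxazol-5-yl)-4-methoxyindole-1-carboxylate, via 2-lithiooxazole 8 (not isolated), via isocyano enolate 9 (not isolated), via 4-iodooxazole 10 (not isolated), via 4-iodo-2-lithiooxazole 11 (not isolated)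
Conditions: LiN(SiMe3)2 (1.2 equiv), THF–DMPU (4:1), −78 °C; I2 (1.2 equiv); then LiN(SiMe3)2 (1.5 equiv), −78 °C; I2 (1.5 equiv), −78 → −20 °C
Reagents that add atoms: iodine, [I][I]
Why: In this deprotonation/electrophilic iodination of a lithiated azole, LiN(SiMe3)2 removes only the oxazole C2–H, lithio species 8 opens in the polar medium to isocyano enolate 9, which takes up iodine at the former C4 and recloses to 10, and a second deprotonation gives 11, whose blocked C4 sends iodine to C2, while the amide base neither exchanges with Ar–Br nor attacks the hindered Boc group and no stereocentre is formed.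

Step 5
Reactants: 12 tert-butyl 6-bromo-3-(2,4-diiodooxazol-5-yl)-4-methoxyindole-1-carboxylate; 13 [1-(tert-butoxycarbonyl)pyrrol-2-yl]boronic acid
Product: 14 tert-butyl 6-bromo-3-{2-[1-(tert-butoxycarbonyl)pyrrol-2-yl]-4-iodooxazol-5-yl}-4-methoxyindole-1-carboxylate
Conditions: 13 (1.1 equiv), Pd(PPh3)4 (5 mol %), Na2CO3 (2 equiv), DME–H2O (4:1), 60 °C
Reagents that add atoms: [1-(tert-butoxycarbonyl)pyrrol-2-yl]boronic acid (13), CC(C)(C)OC(=O)n1cccc1B(O)O
Why: In this site-selective Suzuki–Miyaura coupling zerovalent palladium inserts fastest into the electron-poor, unhindered C2–I bond between O and N, more slowly into the C4–I bond shielded by the peri-crowded 4-methoxyindol-3-yl group, and slowest into C6–Br, so one equivalent of boronic acid gives the C2-pyrrolyl product without forming a stereocentre.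

Step 6
Reactants: 14 tert-butyl 6-bromo-3-{2-[1-(tert-butoxycarbonyl)pyrrol-2-yl]-4-iodooxazol-5-yl}-4-methoxyindole-1-carboxylate
Product: 16 5-(6-bromo-4-methoxy-1H-indol-3-yl)-4-iodo-2-(1H-pyrrol-2-yl)oxazole (the target), via mono-Boc compound 15 (not isolated)
Conditions: NaOMe (0.3 equiv), MeOH–THF (1:1), rt
Reagents that add atoms: none
Why: In this base-catalysed methanolysis of azole carbamates methoxide attacks each Boc carbonyl and expels the stabilised indolide or pyrrolide, which MeOH reprotonates, so both groups leave without the acid that would protodeiodinate C4, and C–I, C–Br and OMe are untouched.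

**Compound list**
1 | 6-bromo-4-methoxy-1H-indole | COc1cc(Br)cc2[nH]ccc12 | starting material
2 | N-[(6-bromo-4-methoxy-1H-indol-3-yl)methylidene]-N-methylmethanaminium dichlorophosphate | COc1cc(Br)cc2[nH]cc(C=[N+](C)C)c12.[O-]P(=O)(Cl)Cl | intermediate (not isolated)
3 | 6-bromo-4-methoxy-1H-indole-3-carbaldehyde | COc1cc(Br)cc2[nH]cc(C=O)c12 | intermediate
4 | p-toluenesulfonylmethyl isocyanide (TosMIC) | Cc1ccc(cc1)S(=O)(=O)C[N+]#[C-] | starting material
5 | rac-trans-5-(6-bromo-4-methoxy-1H-indol-3-yl)-4-tosyl-4,5-dihydrooxazole (racemate, the 4S,5S enantiomer drawn) | O1C=N[C@@H](S(=O)(=O)c2ccc(C)cc2)[C@@H]1c3c[nH]c4cc(Br)cc(OC)c34 | intermediate (not isolated)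
6 | 5-(6-bromo-4-methoxy-1H-indol-3-yl)oxazole | COc1cc(Br)cc2[nH]cc(-c3cnco3)c12 | intermediate
7 | tert-butyl 6-bromo-4-methoxy-3-(oxazol-5-yl)indole-1-carboxylate | COc1cc(Br)cc2n(C(=O)OC(C)(C)C)cc(-c3cnco3)c12 | intermediate
8 | tert-butyl 6-bromo-3-(2-lithiooxazol-5-yl)-4-methoxyindole-1-carboxylate | COc1cc(Br)cc2n(C(=O)OC(C)(C)C)cc(-c3cnc([Li])o3)c12 | intermediate (not isolated)
9 | lithium (Z)-1-[6-bromo-1-(tert-butoxycarbonyl)-4-methoxyindol-3-yl]-2-isocyanoethen-1-olate (ring-opened form of 8) | COc1cc(Br)cc2n(C(=O)OC(C)(C)C)cc(/C(O[Li])=C/[N+]#[C-])c12 | intermediate (not isolated)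
10 | tert-butyl 6-bromo-3-(4-iodooxazol-5-yl)-4-methoxyindole-1-carboxylate | COc1cc(Br)cc2n(C(=O)OC(C)(C)C)cc(-c3ocnc3I)c12 | intermediate (not isolated)
11 | tert-butyl 6-bromo-3-(4-iodo-2-lithiooxazol-5-yl)-4-methoxyindole-1-carboxylate | COc1cc(Br)cc2n(C(=O)OC(C)(C)C)cc(-c3oc([Li])nc3I)c12 | intermediate (not isolated)
12 | tert-butyl 6-bromo-3-(2,4-diiodooxazol-5-yl)-4-methoxyindole-1-carboxylate | COc1cc(Br)cc2n(C(=O)OC(C)(C)C)cc(-c3oc(I)nc3I)c12 | intermediate
13 | [1-(tert-butoxycarbonyl)pyrrol-2-yl]boronic acid | CC(C)(C)OC(=O)n1cccc1B(O)O | starting material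
14 | tert-butyl 6-bromo-3-{2-[1-(tert-butoxycarbonyl)pyrrol-2-yl]-4-iodooxazol-5-yl}-4-methoxyindole-1-carboxylate | COc1cc(Br)cc2n(C(=O)OC(C)(C)C)cc(-c3oc(-c4cccn4C(=O)OC(C)(C)C)nc3I)c12 | intermediate
15 | tert-butyl 2-[5-(6-bromo-4-methoxy-1H-indol-3-yl)-4-iodooxazol-2-yl]pyrrole-1-carboxylate (drawn for loss of the indole Boc first; the order does not matter) | COc1cc(Br)cc2[nH]cc(-c3oc(-c4cccn4C(=O)OC(C)(C)C)nc3I)c12 | intermediate (not isolated)
16 | 5-(6-bromo-4-methoxy-1H-indol-3-yl)-4-iodo-2-(1H-pyrrol-2-yl)oxazole (achiral) | COc1cc(Br)cc2[nH]cc(-c3oc(-c4ccc[nH]4)nc3I)c12 | target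

**Step count**
- Total step count: 6.
- Longest linear sequence: 6 (1 → 3 → 6 → 7 → 12 → 14 → 16).

**Steps most likely to fail**

**Step 5.** Three carbon–halogen bonds compete for palladium, and 13 protodeboronates easily.
- The fallback sets out from 7 and comes back at 14.
- It reverses the order of C–C and C–I bond formation, so palladium is offered only one C–I bond.
- Compound 7 is deprotonated with LiN(SiMe3)2 (1.1 equiv) in THF without DMPU, where the closed lithio form 8 prevails. Quenching with I2 gives tert-butyl 6-bromo-3-(2-iodooxazol-5-yl)-4-methoxyindole-1-carboxylate F5.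
- F5 is coupled with 13 (Pd(PPh3)4, Na2CO3, DME–H2O, 60 °C) to give tert-butyl 6-bromo-3-{2-[1-(tert-butoxycarbonyl)pyrrol-2-yl]oxazol-5-yl}-4-methoxyindole-1-carboxylate F6.
- The one free oxazole carbon of F6 is then iodinated electrophilically with N-iodosuccinimide (DMF, rt to 40 °C). The two Boc groups hold back the pyrrole and indole rings. This gives 14.

**Step 4.** The C4/C2 selectivity of the anion may be poor and the second iodination may stall.
- The fallback sets out from 6 and comes back at 10.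
- It installs the C4 iodine by electrophilic substitution instead of anion chemistry. Oxazole C4 is the terminus of both the indole N–C2=C3–C5'=C4' dienamine and the ring enol ether.
- N-iodosuccinimide (1.0 equiv, THF, 0 °C) converts 6 into 5-(6-bromo-4-methoxy-1H-indol-3-yl)-4-iodooxazole F4.
- Boc2O/DMAP then gives 10, now isolated. Only one clean LiN(SiMe3)2/I2 cycle remains (10 → 11 → 12).

**Step 2.** The N–H aldehyde is a vinylogous amide. It is poorly electrophilic and is crowded by the peri OMe group.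
- The fallback sets out from 1 and comes back at 7.
- It brings in the oxazole ready-made by cross-coupling instead of building it.
- I2/KOH in DMF gives 6-bromo-3-iodo-4-methoxy-1H-indole F1.
- F1 is protected at once (Boc2O, DMAP) as tert-butyl 6-bromo-3-iodo-4-methoxyindole-1-carboxylate F2.
- Suzuki–Miyaura coupling at C3–I, which reacts ahead of C6–Br, uses commercial 5-(4,4,5,5-tetramethyl-1,3,2-dioxaborolan-2-yl)-2-(triisopropylsilyl)oxazole, CC(C)[Si](C(C)C)(C(C)C)c1ncc(o1)B1OC(C)(C)C(C)(C)O1. The conditions are Pd(PPh3)4, Na2CO3, dioxane–H2O, 70 °C. The product is tert-butyl 6-bromo-4-methoxy-3-[2-(triisopropylsilyl)oxazol-5-yl]indole-1-carboxylate F3.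
- Protodesilylation of the labile C2–Si bond with 1 M aq. HCl in THF at rt gives 7.

**Further compounds**
F1 | step 2 | 6-bromo-3-iodo-4-methoxy-1H-indole | COc1cc(Br)cc2[nH]cc(I)c12
F2 | step 2 | tert-butyl 6-bromo-3-iodo-4-methoxyindole-1-carboxylate | COc1cc(Br)cc2n(C(=O)OC(C)(C)C)cc(I)c12
F3 | step 2 | tert-butyl 6-bromo-4-methoxy-3-[2-(triisopropylsilyl)oxazol-5-yl]indole-1-carboxylate | COc1cc(Br)cc2n(C(=O)OC(C)(C)C)cc(-c3cnc(o3)[Si](C(C)C)(C(C)C)C(C)C)c12
F4 | step 4 | 5-(6-bromo-4-methoxy-1H-indol-3-yl)-4-iodooxazole | COc1cc(Br)cc2[nH]cc(-c3ocnc3I)c12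
F5 | step 5 | tert-butyl 6-bromo-3-(2-iodooxazol-5-yl)-4-methoxyindole-1-carboxylate | COc1cc(Br)cc2n(C(=O)OC(C)(C)C)cc(-c3cnc(I)o3)c12
F6 | step 5 | tert-butyl 6-bromo-3-{2-[1-(tert-butoxycarbonyl)pyrrol-2-yl]oxazol-5-yl}-4-methoxyindole-1-carboxylate | COc1cc(Br)cc2n(C(=O)OC(C)(C)C)cc(-c3cnc(-c4cccn4C(=O)OC(C)(C)C)o3)c12
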